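**Retrosynthetic overview**

1. The route rests on ring A'' of unit 2: C8'' carries the ether oxygen that sits on C4' of ring B of unit 1 (genkwanin), and C5'', C7'' and C8a'' carry oxygen in a 1,3,5 pattern. Ring A'' can therefore be folded from a β-polycarbonyl chain, and C8'' can begin as an sp3 ArO–CH2 carbon.
2. Target 18 ⇐ 17 (debenzylation at O4''') ⇐ 16 (methylation of the only unchelated phenol, 7''-OH).
3. 16 ⇐ β-ketoester 14 by forming C7''–C8'' (Dieckmann closure and aromatisation of ring A'', the last ring made).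
4. 14 ⇐ pyranone acid 10 ⇐ tert-butyl ester 9. The C5''–C6'' bond comes from acylation of a malonate half ester, because an ester enolate would first deprotonate C8'' and leave an unreactive dienolate-conjugated ester. Ring C'' (the 4-pyranone) ⇐ ketoester 3 + aroylketene 7.
5. 3 ⇐ genkwanin 1 + tert-butyl 4-chloroacetoacetate 2 (O4'–C8'' bond by SN2). The rings of unit 1 and ring B''' are bought; ring C'' forms in step 3 and ring A'' in step 6.

Key step: step 6

Remark: unprimed and singly primed locants belong to the genkwanin unit, doubly primed to the chromone of unit 2 and triply primed to its 2-aryl ring; the target has no stereocentre, so no step sets or endangers configuration.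

**Step 1**
Reactants: 1 genkwanin (5-hydroxy-2-(4-hydroxyphenyl)-7-methoxy-4H-chromen-4-one); 2 tert-butyl 4-chloro-3-oxobutanoate
Product: 3 tert-butyl 4-[4-(5-hydroxy-7-methoxy-4-oxo-4H-chromen-2-yl)phenoxy]-3-oxobutanoate
Conditions: NaH (3.2 equiv), DMF, 0 °C; then 2 (1.2 equiv), 0 °C → rt; aq. NH4Cl
Reagents that add atoms: none
Why: Williamson etherification at the primary α-chloroketone carbon; the ketoester is held as its sodium enolate, and the chelated 5-phenoxide is far less nucleophilic than the 4'-phenoxide, so alkylation should occur at O4' only.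

**Step 2**
Reactants: 4 4-benzyloxybenzoic acid; 5 Meldrum's acid (2,2-dimethyl-1,3-dioxane-4,6-dione)
Product: 6 5-[(4-benzyloxyphenyl)(hydroxy)methylidene]-2,2-dimethyl-1,3-dioxane-4,6-dione
Conditions: DCC, DMAP, CH2Cl2, 0 °C → rt; cold aq. KHSO4 wash
Reagents that add atoms: none
Why: Carbodiimide activation of the acid and C-acylation of Meldrum's acid (Steglich-type), with the product held as its stable enol.

**Step 3**
Reactants: 3 tert-butyl 4-[4-(5-hydroxy-7-methoxy-4-oxo-4H-chromen-2-yl)phenoxy]-3-oxobutanoate; 6 the acyl Meldrum's acid of step 2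
Product: 9 tert-butyl 6-(4-benzyloxyphenyl)-2-{[4-(5-hydroxy-7-methoxy-4-oxo-4H-chromen-2-yl)phenoxy]methyl}-4-oxo-4H-pyran-3-carboxylate, via aroylketene 7 (not isolated), via open-chain tricarbonyl ester 8 (not isolated)
Conditions: 6 (1.5 equiv), PhMe, 80 °C, N2 sweep; then PPTS (cat.), 50 °C
Reagents that add atoms: none
Why: Thermal retro-[4+2] fragmentation of 6 gives ketene 7, the enol carbon C2 of 3 adds to the ketene carbon (acylketene C-acylation, a formal hetero-Diels–Alder reaction), and tricarbonyl 8 cyclodehydrates to the 4-pyranone; the bulky tert-butyl ester disfavours the competing lactonisation to a 2-pyranone.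

**Step 4**
Reactants: 9 the tert-butyl pyranone-3-carboxylate of step 3
Product: 10 6-(4-benzyloxyphenyl)-2-{[4-(5-hydroxy-7-methoxy-4-oxo-4H-chromen-2-yl)phenoxy]methyl}-4-oxo-4H-pyran-3-carboxylic acid
Conditions: TFA/CH2Cl2 (1:3), 0 °C → rt
Reagents that add atoms: none
Why: Acidolysis of the tert-butyl ester by alkyl–oxygen cleavage, which does not depend on access to the flanked carbonyl; the aryl benzyl and methyl ethers, the ArO–CH2 ether and both pyranone rings should be stable to TFA at rt.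

**Step 5**
Reactants: 10 the pyranone-3-carboxylic acid of step 4; 11 potassium methyl malonate (KO2CCH2CO2Me)
Product: 14 methyl 3-[6-(4-benzyloxyphenyl)-2-{[4-(5-hydroxy-7-methoxy-4-oxo-4H-chromen-2-yl)phenoxy]methyl}-4-oxo-4H-pyran-3-yl]-3-oxopropanoate, via acyl imidazolide 12 (not isolated), via acylmalonic half ester 13 (not isolated)
Conditions: 1,1'-carbonyldiimidazole (1.1 equiv), THF, rt; then 11, MgCl2, Et3N, MeCN/THF, rt → 45 °C; aq. HCl
Reagents that add atoms: 1,1'-carbonyldiimidazole, O=C(n1ccnc1)n1ccnc1 (supplies the imidazolyl group of 12 only; none of its atoms remain in 14)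
Why: Masamune–Brooks homologation, in which the magnesium enolate of the malonate half ester is C-acylated by the imidazolide and then decarboxylates; the medium is nearly neutral, so the pyranone should not be opened and C8'' should not be deprotonated.

**Step 6**
Reactants: 14 the β-ketoester of step 5
Product: 16 2-(4-benzyloxyphenyl)-5,7-dihydroxy-8-[4-(5-hydroxy-7-methoxy-4-oxo-4H-chromen-2-yl)phenoxy]-4H-chromen-4-one (the 7''-O-demethyl-4'''-O-benzyl target), via ring-closed trione 15 (not isolated)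
Conditions: LiN(iPr)2 (4.5 equiv), THF, −78 °C → 0 °C; aq. HCl
Reagents that add atoms: none
Why: LiN(iPr)2 removes in turn the 5-OH proton, a C6'' proton of the β-ketoester and a C8'' proton (the γ-position of the pyranone vinylogous ester, further acidified by the aryloxy group); the C8'' dienolate carbon then adds to the ester carbonyl C7'', methoxide leaves to give trione 15, and 15 is deprotonated at once and tautomerises on acidic work-up to the 5'',7''-dihydroxy ring A''. The closest known reaction type is the base-induced Dieckmann (intramolecular Claisen) aromatisation of polyketide-type β-polycarbonyl esters, combined with the established γ-deprotonation and C-acylation of 2-alkyl-4-pyranones. Ring A'' closes in a 6-exo-trig mode (C8'' onto the exocyclic C7''=O), and no stereocentre survives because C8'' becomes sp2 on enolisation. The step needs C8'' and not C6'' as the nucleophile, and C7'' and not C5'' as the electrophile: C6'' is deprotonated first, which masks the C5'' ketone as an enolate, attack of C8'' on C5'' would give a four-membered ring, and the C6'' enolate has no carbonyl within reach of a five- or six-membered closure. The position of the aryloxy group is fixed beforehand, because O1'' already joins C2'' to C8a'', the carbon that carries the ArO–CH2 group, so a 6''-aryloxy isomer cannot arise. Formation of the aromatic resorcinol dianion makes the closure irreversible and should pull the reluctant attack on an enolate-conjugated ester forward.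

**Step 7**
Reactants: 16 the 5'',7''-diol of step 6
Product: 17 2-(4-benzyloxyphenyl)-5-hydroxy-8-[4-(5-hydroxy-7-methoxy-4-oxo-4H-chromen-2-yl)phenoxy]-7-methoxy-4H-chromen-4-one
Conditions: MeI (1.1 equiv), K2CO3 (1.1 equiv), acetone, rt
Reagents that add atoms: iodomethane, CI
Why: Williamson O-methylation; the 7''-OH is the only phenol not hydrogen-bonded to a C4 carbonyl and is the most acidic, so one equivalent of MeI with carbonate should methylate it alone (the usual 7-over-5 selectivity of 5,7-dihydroxyflavones).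

**Step 8**
Reactants: 17 the benzyl ether of step 7
Product: 18 5-hydroxy-2-(4-hydroxyphenyl)-8-[4-(5-hydroxy-7-methoxy-4-oxo-4H-chromen-2-yl)phenoxy]-7-methoxy-4H-chromen-4-one (target, CNP0415865.0)
Conditions: H2 (1 atm), 10% Pd/C, THF/MeOH, rt
Reagents that add atoms: none
Why: Hydrogenolysis of the benzyl aryl ether over Pd/C; the flavone C2=C3 bonds, the diaryl ether and the methyl ethers should be inert at 1 atm and rt.

**Compound list**

1 | genkwanin, 5-hydroxy-2-(4-hydroxyphenyl)-7-methoxy-4H-chromen-4-one | COc1cc(O)c2c(=O)cc(-c3ccc(O)cc3)oc2c1 | starting material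
2 | tert-butyl 4-chloro-3-oxobutanoate | CC(C)(C)OC(=O)CC(=O)CCl | starting material
3 | tert-butyl 4-[4-(5-hydroxy-7-methoxy-4-oxo-4H-chromen-2-yl)phenoxy]-3-oxobutanoate | CC(C)(C)OC(=O)CC(=O)COc1ccc(-c2cc(=O)c3c(O)cc(OC)cc3o2)cc1 | intermediate
4 | 4-benzyloxybenzoic acid | O=C(O)c1ccc(OCc2ccccc2)cc1 | starting material
5 | Meldrum's acid, 2,2-dimethyl-1,3-dioxane-4,6-dione | CC1(C)OC(=O)CC(=O)O1 | starting material
6 | 5-[(4-benzyloxyphenyl)(hydroxy)methylidene]-2,2-dimethyl-1,3-dioxane-4,6-dione | CC1(C)OC(=O)C(=C(O)c2ccc(OCc3ccccc3)cc2)C(=O)O1 | intermediate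
7 | (4-benzyloxybenzoyl)ketene, 3-(4-benzyloxyphenyl)-3-oxoprop-1-en-1-one (not isolated) | O=C=CC(=O)c1ccc(OCc2ccccc2)cc1 | intermediate
8 | tert-butyl 5-(4-benzyloxyphenyl)-2-{[4-(5-hydroxy-7-methoxy-4-oxo-4H-chromen-2-yl)phenoxy]acetyl}-3,5-dioxopentanoate (not isolated) | CC(C)(C)OC(=O)C(C(=O)COc1ccc(-c2cc(=O)c3c(O)cc(OC)cc3o2)cc1)C(=O)CC(=O)c1ccc(OCc2ccccc2)cc1 | intermediate
9 | tert-butyl 6-(4-benzyloxyphenyl)-2-{[4-(5-hydroxy-7-methoxy-4-oxo-4H-chromen-2-yl)phenoxy]methyl}-4-oxo-4H-pyran-3-carboxylate | CC(C)(C)OC(=O)c1c(COc2ccc(-c3cc(=O)c4c(O)cc(OC)cc4o3)cc2)oc(-c2ccc(OCc3ccccc3)cc2)cc1=O | intermediate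
10 | 6-(4-benzyloxyphenyl)-2-{[4-(5-hydroxy-7-methoxy-4-oxo-4H-chromen-2-yl)phenoxy]methyl}-4-oxo-4H-pyran-3-carboxylic acid | O=C(O)c1c(COc2ccc(-c3cc(=O)c4c(O)cc(OC)cc4o3)cc2)oc(-c2ccc(OCc3ccccc3)cc2)cc1=O | intermediate
11 | potassium methyl malonate (KO2CCH2CO2Me) | COC(=O)CC(=O)[O-].[K+] | starting material
12 | 6-(4-benzyloxyphenyl)-2-{[4-(5-hydroxy-7-methoxy-4-oxo-4H-chromen-2-yl)phenoxy]methyl}-3-(1H-imidazol-1-ylcarbonyl)-4H-pyran-4-one (not isolated) | O=C(c1c(COc2ccc(-c3cc(=O)c4c(O)cc(OC)cc4o3)cc2)oc(-c2ccc(OCc3ccccc3)cc2)cc1=O)n1ccnc1 | intermediate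
13 | 2-(methoxycarbonyl)-3-oxo-3-[6-(4-benzyloxyphenyl)-2-{[4-(5-hydroxy-7-methoxy-4-oxo-4H-chromen-2-yl)phenoxy]methyl}-4-oxo-4H-pyran-3-yl]propanoic acid (racemic, not isolated) | COC(=O)C(C(=O)O)C(=O)c1c(COc2ccc(-c3cc(=O)c4c(O)cc(OC)cc4o3)cc2)oc(-c2ccc(OCc3ccccc3)cc2)cc1=O | intermediate
14 | methyl 3-[6-(4-benzyloxyphenyl)-2-{[4-(5-hydroxy-7-methoxy-4-oxo-4H-chromen-2-yl)phenoxy]methyl}-4-oxo-4H-pyran-3-yl]-3-oxopropanoate | COC(=O)CC(=O)c1c(COc2ccc(-c3cc(=O)c4c(O)cc(OC)cc4o3)cc2)oc(-c2ccc(OCc3ccccc3)cc2)cc1=O | intermediate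
15 | 2-(4-benzyloxyphenyl)-8-[4-(5-hydroxy-7-methoxy-4-oxo-4H-chromen-2-yl)phenoxy]-6H-chromene-4,5,7(8H)-trione (racemic at C8'', stereocentre lost on enolisation, not isolated) | O=C1CC(=O)C(Oc3ccc(-c4cc(=O)c5c(O)cc(OC)cc5o4)cc3)c2oc(-c3ccc(OCc4ccccc4)cc3)cc(=O)c12 | intermediate
16 | 2-(4-benzyloxyphenyl)-5,7-dihydroxy-8-[4-(5-hydroxy-7-methoxy-4-oxo-4H-chromen-2-yl)phenoxy]-4H-chromen-4-one | O=c1cc(-c2ccc(OCc3ccccc3)cc2)oc2c(Oc3ccc(-c4cc(=O)c5c(O)cc(OC)cc5o4)cc3)c(O)cc(O)c12 | intermediate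
17 | 2-(4-benzyloxyphenyl)-5-hydroxy-8-[4-(5-hydroxy-7-methoxy-4-oxo-4H-chromen-2-yl)phenoxy]-7-methoxy-4H-chromen-4-one | COc1cc(O)c2c(=O)cc(-c3ccc(Oc4c(OC)cc(O)c5c(=O)cc(-c6ccc(OCc7ccccc7)cc6)oc45)cc3)oc2c1 | intermediate
18 | 5-hydroxy-2-(4-hydroxyphenyl)-8-[4-(5-hydroxy-7-methoxy-4-oxo-4H-chromen-2-yl)phenoxy]-7-methoxy-4H-chromen-4-one | COc1cc(O)c2c(=O)cc(-c3ccc(Oc4c(OC)cc(O)c5c(=O)cc(-c6ccc(O)cc6)oc45)cc3)oc2c1 | target

**Step count and risks**

Total step count: 8. Longest linear sequence: 7 steps (1 → 3 → 9 → 10 → 14 → 16 → 17 → 18; the branch from 4 through 6 is equally long).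

Steps most likely to fail:

Step 6. The C7'' ester is conjugated with the C5''–C6'' enolate, so attack by the C8'' dienolate may stall; the polyanion may also aggregate or condense intermolecularly before it cyclises. The fallback sets out from acid 10 and returns at 16, and it replaces the ester by a thioester so that no trianion is needed. Acid 10 is activated as imidazolide 12 as in step 5 and combined with Mg(O2CCH2COSPh)2 (from 3-oxo-3-(phenylsulfanyl)propanoic acid, MgCl2, Et3N), which after decarboxylation should give S-phenyl 3-[6-(4-benzyloxyphenyl)-2-{[4-(5-hydroxy-7-methoxy-4-oxo-4H-chromen-2-yl)phenoxy]methyl}-4-oxo-4H-pyran-3-yl]-3-oxopropanethioate F1. With DBU in MeCN (rt → 50 °C) the thioester enolate can shed thiophenolate to the acylketene 3-[6-(4-benzyloxyphenyl)-2-{[4-(5-hydroxy-7-methoxy-4-oxo-4H-chromen-2-yl)phenoxy]methyl}-4-oxo-4H-pyran-3-yl]-3-oxoprop-1-en-1-one F2. Its ketene carbon C7'' lies next to the C8'' methylene, and amine-mediated tautomerisation to the C8'' dienol followed by addition to the ketene (or direct thio-Claisen attack on F1) should close ring A'' to 16.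

Step 3. C-acylation of the enol by ketene 7 may be overtaken by O-acylation of the enol or of the chelated 5-hydroxyl, by lactonisation of 8 to a 2-pyranone, by capture of 7 by the released acetone, or by thermal loss of isobutene from the tert-butyl β-ketoester. The fallback sets out from 3 and returns at 9. Ketoester 3 is condensed with pyrrolidine (cat. AcOH, 4 Å sieves, CH2Cl2, rt) to tert-butyl (E)-4-[4-(5-hydroxy-7-methoxy-4-oxo-4H-chromen-2-yl)phenoxy]-3-(pyrrolidin-1-yl)but-2-enoate F3. This is heated with 6 in PhMe at 80 °C. The enamine carbon is a much better partner for ketene 7 than any oxygen nucleophile in the molecule, and F3, not being a β-ketoester, cannot fragment to isobutene. The cycloadduct should lose pyrrolidine (PPTS) to give 9.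

Step 1. Self-alkylation of the chloro ketoester enolate may outrun displacement by the weakly nucleophilic 4'-phenoxide, and some 5-O-alkylation is possible. The fallback sets out from 1 and returns at 3. Genkwanin is alkylated with methyl bromoacetate (K2CO3, acetone, rt) to methyl [4-(5-hydroxy-7-methoxy-4-oxo-4H-chromen-2-yl)phenoxy]acetate F4. Saponification (LiOH, THF/H2O, 0 °C → rt) should give [4-(5-hydroxy-7-methoxy-4-oxo-4H-chromen-2-yl)phenoxy]acetic acid F5. 1,1'-Carbonyldiimidazole converts it into 1-{[4-(5-hydroxy-7-methoxy-4-oxo-4H-chromen-2-yl)phenoxy]acetyl}-1H-imidazole F6, which is homologated with KO2CCH2CO2C(CH3)3, MgCl2 and Et3N (MeCN, rt) to 3.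

**Further compounds**

F1 | step 6 | S-phenyl 3-[6-(4-benzyloxyphenyl)-2-{[4-(5-hydroxy-7-methoxy-4-oxo-4H-chromen-2-yl)phenoxy]methyl}-4-oxo-4H-pyran-3-yl]-3-oxopropanethioate | O=C(CC(=O)Sc1ccccc1)c1c(COc2ccc(-c3cc(=O)c4c(O)cc(OC)cc4o3)cc2)oc(-c2ccc(OCc3ccccc3)cc2)cc1=O
F2 | step 6 | 3-[6-(4-benzyloxyphenyl)-2-{[4-(5-hydroxy-7-methoxy-4-oxo-4H-chromen-2-yl)phenoxy]methyl}-4-oxo-4H-pyran-3-yl]-3-oxoprop-1-en-1-one | O=C=CC(=O)c1c(COc2ccc(-c3cc(=O)c4c(O)cc(OC)cc4o3)cc2)oc(-c2ccc(OCc3ccccc3)cc2)cc1=O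
F3 | step 3 | tert-butyl (E)-4-[4-(5-hydroxy-7-methoxy-4-oxo-4H-chromen-2-yl)phenoxy]-3-(pyrrolidin-1-yl)but-2-enoate | CC(C)(C)OC(=O)/C=C(/N1CCCC1)COc1ccc(-c2cc(=O)c3c(O)cc(OC)cc3o2)cc1
F4 | step 1 | methyl [4-(5-hydroxy-7-methoxy-4-oxo-4H-chromen-2-yl)phenoxy]acetate | COC(=O)COc1ccc(-c2cc(=O)c3c(O)cc(OC)cc3o2)cc1
F5 | step 1 | [4-(5-hydroxy-7-methoxy-4-oxo-4H-chromen-2-yl)phenoxy]acetic acid | O=C(O)COc1ccc(-c2cc(=O)c3c(O)cc(OC)cc3o2)cc1
F6 | step 1 | 1-{[4-(5-hydroxy-7-methoxy-4-oxo-4H-chromen-2-yl)phenoxy]acetyl}-1H-imidazole | O=C(COc1ccc(-c2cc(=O)c3c(O)cc(OC)cc3o2)cc1)n1ccnc1
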